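**Retrosynthetic overview**

1. The target is a 1,2-dioxane (O1–O2–C3–C4–C5–C6) with the (2R)-propanoate arm on C3 and, on C6, a methyl group and the homofarnesyl chain. The side-chain C1'–C2' bond and the C6–O1 bond are disconnected together, giving the C10 silylperoxy ester 17 and (2E,6E)-farnesyl chloride 18.
2. The forward key step copies head-to-tail prenyl transfer of terpene chain elongation: the isopropenyl CH2 of 17 attacks C1 of the farnesyl cation. The resulting tertiary cation is intercepted by peroxide oxygen instead of losing a proton.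
3. Enabling feature: C6 is the tertiary carbon of an isopentenyl unit (CH3, exocyclic CH2 = C1') and also the carbon bonded to O1. O1–O2 is anchored on C3, so the silylperoxy oxygen sits six atoms from the cation and closes the only ring (6-exo) in the last step.
4. 17 comes from methyl acetoacetate and methallyl chloride: C3 by Noyori hydrogenation, C2 by Fráter–Seebach methylation (2,3-anti), then peroxide introduction by SN2 inversion at C3 (2,3-syn) at the C1-alcohol level and re-oxidation of C1 to the methyl ester.
5. C6 is set in the key step by a chair-like closure.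

Key step: step 13

Remark: the tetrahydropyranyl peroxyacetals 12–15 are carried as mixtures of epimers at the acetal carbon (removed in step 11), so that centre is left undefined in their SMILES; (2E,6E)-farnesyl chloride 18 is taken as the commercial reagent.

Step 1
Reactants: 1 methyl acetoacetate; 2 3-chloro-2-methylprop-1-ene (methallyl chloride)
Product: 3 methyl 6-methyl-3-oxohept-6-enoate
Conditions: NaH, THF, 0 °C; n-BuLi, 0 °C; then 2, 0 °C to rt; aq. HCl
Reagents that add atoms: none
Why: γ-Alkylation of the acetoacetate dianion, in which only the terminal, more basic carbanion reacts with the allylic chloride by SN2, so the chain is extended without touching the α-position and no stereocentre is formed.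

Step 2
Reactants: 3 methyl 6-methyl-3-oxohept-6-enoate
Product: 4 methyl (3R)-3-hydroxy-6-methylhept-6-enoate
Conditions: RuCl2[(R)-BINAP] (0.5 mol %), H2 (4 atm), MeOH, 50 °C, stopped after one equivalent of H2
Reagents that add atoms: none
Why: Noyori asymmetric hydrogenation of a β-keto ester, in which the ester-chelated ketone is reduced on the Ru–(R)-BINAP template to the (3R)-alcohol while the remote, non-directing 1,1-disubstituted olefin is expected to survive at low pressure.

Step 3
Reactants: 4 methyl (3R)-3-hydroxy-6-methylhept-6-enoate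
Product: 5 methyl (2R,3R)-3-hydroxy-2,6-dimethylhept-6-enoate
Conditions: LDA (2.2 equiv), THF, −78 to −20 °C; MeI, DMPU, −78 to 0 °C; aq. HCl
Reagents that add atoms: iodomethane, CI
Why: Fráter–Seebach alkylation, in which the lithium alkoxide–enolate dianion is a rigid chelate and iodomethane enters anti to the C3 alkyl arm, which should set C2 as R in a 2,3-anti relationship.

Step 4
Reactants: 5 methyl (2R,3R)-3-hydroxy-2,6-dimethylhept-6-enoate
Product: 6 (2S,3R)-2,6-dimethylhept-6-ene-1,3-diol
Conditions: LiAlH4, THF, 0 °C; NaOH/H2O work-up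
Reagents that add atoms: none
Why: Hydride reduction of the ester to the primary alcohol, which leaves the olefin and both stereocentres untouched (the C2 descriptor changes to S only through the priority change).

Step 5
Reactants: 6 (2S,3R)-2,6-dimethylhept-6-ene-1,3-diol
Product: 7 (2S,3R)-1-[(tert-butyldiphenylsilyl)oxy]-2,6-dimethylhept-6-en-3-ol
Conditions: TBDPSCl (1.05 equiv), imidazole, CH2Cl2, 0 °C
Reagents that add atoms: tert-butyl(chloro)diphenylsilane, CC(C)(C)[Si](Cl)(c1ccccc1)c1ccccc1
Why: Silyl ether formation in which the bulky silyl chloride discriminates the primary from the hindered secondary hydroxyl on steric grounds.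

Step 6
Reactants: 8 3,4-dihydro-2H-pyran; 9 hydrogen peroxide
Product: 10 2-hydroperoxytetrahydro-2H-pyran
Conditions: 50 % aq. H2O2 (excess), cat. H2SO4, 0 °C
Reagents that add atoms: none
Why: Acid-catalysed Markovnikov addition of hydrogen peroxide to the enol ether through the cyclic oxocarbenium ion (peroxyacetal formation), with excess peroxide to suppress the bis-adduct.

Step 7
Reactants: 7 (2S,3R)-1-[(tert-butyldiphenylsilyl)oxy]-2,6-dimethylhept-6-en-3-ol; 10 2-hydroperoxytetrahydro-2H-pyran
Product: 12 tert-butyl{[(2S,3S)-2,6-dimethyl-3-(tetrahydro-2H-pyran-2-ylperoxy)hept-6-en-1-yl]oxy}diphenylsilane, via secondary triflate 11 (not isolated)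
Conditions: Tf2O, 2,6-lutidine, CH2Cl2, −78 °C; then 10, KOtBu, THF, −78 to 0 °C
Reagents that add atoms: trifluoromethanesulfonic anhydride, O=S(=O)(OS(=O)(=O)C(F)(F)F)C(F)(F)F (triflyl group present in 11 only)
Why: Williamson-type SN2 alkylation of a hydroperoxide anion by a secondary alkyl triflate, in which the α-effect nucleophile should displace the cold-generated triflate with inversion at C3 and so turn the 2,3-anti alcohol into the 2,3-syn peroxide with the (3S) centre of the target, at a C1 oxidation level that has no acidic α-hydrogen for elimination.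

Step 8
Reactants: 12 tert-butyl{[(2S,3S)-2,6-dimethyl-3-(tetrahydro-2H-pyran-2-ylperoxy)hept-6-en-1-yl]oxy}diphenylsilane
Product: 13 (2S,3S)-2,6-dimethyl-3-(tetrahydro-2H-pyran-2-ylperoxy)hept-6-en-1-ol
Conditions: TBAF, AcOH (1:1), THF, 0 °C to rt
Reagents that add atoms: none
Why: Fluoride-mediated cleavage of the silyl ether, buffered with acetic acid so that the base-sensitive secondary peroxide is not exposed to alkoxide.

Step 9
Reactants: 13 (2S,3S)-2,6-dimethyl-3-(tetrahydro-2H-pyran-2-ylperoxy)hept-6-en-1-ol
Product: 14 (2R,3S)-2,6-dimethyl-3-(tetrahydro-2H-pyran-2-ylperoxy)hept-6-enoic acid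
Conditions: TEMPO (20 mol %), PhI(OAc)2 (2.2 equiv), MeCN/pH 7 phosphate buffer, rt
Reagents that add atoms: water, O
Why: TEMPO/oxoammonium oxidation, which takes the primary alcohol through the aldehyde hydrate to the acid under near-neutral conditions, so the β-peroxy group should not be eliminated, C2 should not epimerise, and the peroxyacetal and olefin stay inert.

Step 10
Reactants: 14 (2R,3S)-2,6-dimethyl-3-(tetrahydro-2H-pyran-2-ylperoxy)hept-6-enoic acid
Product: 15 methyl (2R,3S)-2,6-dimethyl-3-(tetrahydro-2H-pyran-2-ylperoxy)hept-6-enoate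
Conditions: TMSCHN2, toluene/MeOH (4:1), 0 °C
Reagents that add atoms: (trimethylsilyl)diazomethane, C[Si](C)(C)C=[N+]=[N-]
Why: O-Methylation of the carboxylic acid with a diazoalkane, a neutral esterification that avoids any enolisation next to the β-peroxy group.

Step 11
Reactants: 15 methyl (2R,3S)-2,6-dimethyl-3-(tetrahydro-2H-pyran-2-ylperoxy)hept-6-enoate
Product: 16 methyl (2R,3S)-3-hydroperoxy-2,6-dimethylhept-6-enoate
Conditions: PPTS (cat.), MeOH, rt
Reagents that add atoms: none
Why: Acid-catalysed transacetalisation (methanolysis) of the tetrahydropyranyl peroxyacetal, which releases the secondary hydroperoxide without breaking the C3–O bond, so the configuration is retained.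

Step 12
Reactants: 16 methyl (2R,3S)-3-hydroperoxy-2,6-dimethylhept-6-enoate
Product: 17 methyl (2R,3S)-2,6-dimethyl-3-[(triethylsilyl)peroxy]hept-6-enoate
Conditions: Et3SiCl, imidazole, DMF, 0 °C
Reagents that add atoms: chlorotriethylsilane, CC[Si](Cl)(CC)CC
Why: Silylation of the hydroperoxide O–H with a silyl chloride and a weak base, which gives the non-protic triethylsilyl peroxide needed as a desilylating terminator for the cationic key step.

Step 13
Reactants: 17 methyl (2R,3S)-2,6-dimethyl-3-[(triethylsilyl)peroxy]hept-6-enoate; 18 (2E,6E)-1-chloro-3,7,11-trimethyldodeca-2,6,10-triene ((2E,6E)-farnesyl chloride)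
Product: 20 methyl (2R)-2-[(3S,6R)-6-methyl-6-[(3E,7E)-4,8,12-trimethyltrideca-3,7,11-trien-1-yl]-1,2-dioxan-3-yl]propanoate (CNP0145612.1), via C6 tertiary carbenium ion 19 (not isolated)
Conditions: ZnCl2·OEt2 (0.5 equiv), 2,6-di-tert-butyl-4-methylpyridine (0.2 equiv), CH2Cl2, −78 °C; 18 (1 equiv) added over 2 h to 17 (2.5 equiv, excess recovered); then −40 °C
Reagents that add atoms: none
Why: Proposed new method: ZnCl2 ionises 18 to the (2E,6E)-farnesyl cation, whose primary terminus is attacked by the CH2 terminus of the isopropenyl group of 17 (the head-to-tail prenyl-transfer event of terpene biosynthesis); the tertiary cation 19 at C6 is then captured by the silylated peroxy oxygen and the silyl group leaves as Et3SiCl, which returns ZnCl2. The closest known reaction types are the ZnCl2-promoted 1:1 addition of allylic chlorides to 1,1-disubstituted alkenes and the Lewis-acid [3+2] annulation of triethylsilylperoxy carbenium ions with alkenes, in which an alkene-derived tertiary cation is closed by the silylperoxy oxygen with loss of silicon; electrophile-induced cycloperoxidations of unsaturated hydroperoxides show the same ring size. The 1,2-dioxane closes in a 6-exo mode (O1 onto C6, the former olefinic CH2 staying exocyclic as C1'). The new C6 centre is set in a chair-like closure with the C3 propanoate arm equatorial and the longer homofarnesyl arm equatorial in preference to methyl, which leads to (6R); this bias is expected to be modest and the C6 epimer would be removed by chromatography. The step needs chemoselectivity for the 1,1-disubstituted olefin of 17 over the trisubstituted olefins of 18 and 20 (relied on: anchimeric assistance by the peroxy oxygen, excess 17, slow addition of 18 at −78 °C), attack at C1 rather than C3 of the allyl cation (sterics), and retention of the 2E geometry (no allyl-cation rotation at −78 °C).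

**Compound list**

1 | methyl acetoacetate | COC(=O)CC(C)=O | starting material
2 | 3-chloro-2-methylprop-1-ene | ClCC(C)=C | starting material
3 | methyl 6-methyl-3-oxohept-6-enoate | COC(=O)CC(=O)CCC(C)=C | intermediate
4 | methyl (3R)-3-hydroxy-6-methylhept-6-enoate | COC(=O)C[C@H](O)CCC(C)=C | intermediate
5 | methyl (2R,3R)-3-hydroxy-2,6-dimethylhept-6-enoate | COC(=O)[C@H](C)[C@H](O)CCC(C)=C | intermediate
6 | (2S,3R)-2,6-dimethylhept-6-ene-1,3-diol | OC[C@H](C)[C@H](O)CCC(C)=C | intermediate
7 | (2S,3R)-1-[(tert-butyldiphenylsilyl)oxy]-2,6-dimethylhept-6-en-3-ol | CC(C)(C)[Si](c1ccccc1)(c1ccccc1)OC[C@H](C)[C@H](O)CCC(C)=C | intermediate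
8 | 3,4-dihydro-2H-pyran | C1=COCCC1 | starting material
9 | hydrogen peroxide | OO | starting material
10 | 2-hydroperoxytetrahydro-2H-pyran | OOC1CCCCO1 | intermediate
11 | (2S,3R)-1-[(tert-butyldiphenylsilyl)oxy]-2,6-dimethylhept-6-en-3-yl trifluoromethanesulfonate | CC(C)(C)[Si](c1ccccc1)(c1ccccc1)OC[C@H](C)[C@H](OS(=O)(=O)C(F)(F)F)CCC(C)=C | intermediate (not isolated)
12 | tert-butyl{[(2S,3S)-2,6-dimethyl-3-(tetrahydro-2H-pyran-2-ylperoxy)hept-6-en-1-yl]oxy}diphenylsilane | CC(C)(C)[Si](c1ccccc1)(c1ccccc1)OC[C@H](C)[C@@H](OOC1CCCCO1)CCC(C)=C | intermediate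
13 | (2S,3S)-2,6-dimethyl-3-(tetrahydro-2H-pyran-2-ylperoxy)hept-6-en-1-ol | OC[C@H](C)[C@@H](OOC1CCCCO1)CCC(C)=C | intermediate
14 | (2R,3S)-2,6-dimethyl-3-(tetrahydro-2H-pyran-2-ylperoxy)hept-6-enoic acid | OC(=O)[C@H](C)[C@@H](OOC1CCCCO1)CCC(C)=C | intermediate
15 | methyl (2R,3S)-2,6-dimethyl-3-(tetrahydro-2H-pyran-2-ylperoxy)hept-6-enoate | COC(=O)[C@H](C)[C@@H](OOC1CCCCO1)CCC(C)=C | intermediate
16 | methyl (2R,3S)-3-hydroperoxy-2,6-dimethylhept-6-enoate | COC(=O)[C@H](C)[C@@H](OO)CCC(C)=C | intermediate
17 | methyl (2R,3S)-2,6-dimethyl-3-[(triethylsilyl)peroxy]hept-6-enoate | COC(=O)[C@H](C)[C@@H](OO[Si](CC)(CC)CC)CCC(C)=C | intermediate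
18 | (2E,6E)-1-chloro-3,7,11-trimethyldodeca-2,6,10-triene | ClC/C=C(\C)CC/C=C(\C)CCC=C(C)C | starting material
19 | C6 tertiary carbenium ion of the farnesylated silylperoxy ester | COC(=O)[C@H](C)[C@@H](OO[Si](CC)(CC)CC)CC[C+](C)CC/C=C(\C)CC/C=C(\C)CCC=C(C)C | intermediate (not isolated)
20 | methyl (2R)-2-[(3S,6R)-6-methyl-6-[(3E,7E)-4,8,12-trimethyltrideca-3,7,11-trien-1-yl]-1,2-dioxan-3-yl]propanoate | COC(=O)[C@H](C)[C@@H]1CC[C@@](C)(CC/C=C(\C)CC/C=C(\C)CCC=C(C)C)OO1 | target

**Step count and risks**

Total: 13 steps. Longest linear sequence: 12 steps (steps 1–5 and 7–13; step 6 prepares the peroxide reagent 10).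

Step 13 (proposed new method). The farnesyl cation may be consumed by trisubstituted olefins (oligomerisation) or by its own distal olefin after allylic isomerisation (cyclisation). Cation 19 may lose a proton before the peroxide captures it, and facial discrimination at C6 may be weak. The fallback uses known reactions only and runs from 16 back to 20:
- Epoxidation of the isopropenyl group of 16 with m-CPBA (NaHCO3, CH2Cl2, 0 °C) would give methyl (2R,3S)-3-hydroperoxy-2-methyl-5-(2-methyloxiran-2-yl)pentanoate F1 as both oxirane epimers.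
- Acid catalysis (CSA, CH2Cl2) would close the 1,2-dioxane by 6-exo attack of the hydroperoxide on the tertiary epoxide carbon with inversion. This gives methyl (2R)-2-[(3S,6S)-6-(hydroxymethyl)-6-methyl-1,2-dioxan-3-yl]propanoate F2 and its C6 epimer methyl (2R)-2-[(3S,6R)-6-(hydroxymethyl)-6-methyl-1,2-dioxan-3-yl]propanoate F3, to be separated by chromatography.
- Dess–Martin oxidation of F2 would give the non-enolisable aldehyde methyl (2R)-2-[(3S,6S)-6-formyl-6-methyl-1,2-dioxan-3-yl]propanoate F4.
- Wittig olefination would use the ylide from [(2E,6E)-3,7,11-trimethyldodeca-2,6,10-trien-1-yl]triphenylphosphonium bromide F5 (from commercial (2E,6E)-farnesyl bromide and PPh3; NaHMDS, THF, −78 °C). It would give the diene methyl (2R)-2-[(3S,6S)-6-methyl-6-[(3E,7E)-4,8,12-trimethyltrideca-1,3,7,11-tetraen-1-yl]-1,2-dioxan-3-yl]propanoate F6 as a 1E/1Z mixture.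
- Diimide (potassium azodicarboxylate, AcOH, MeOH, 0 °C) should reduce only the disubstituted C1'=C2' olefin, sparing the trisubstituted olefins and the O–O bond, to give 20.

Step 7. The basic peroxide anion may eliminate the hindered secondary triflate (E2) faster than it substitutes it. The fallback runs from 7 back to 12 and gives up stereospecificity at C3 in favour of a base-free substitution:
- Appel iodination (PPh3, I2, imidazole, toluene) would give mainly the inverted iodide tert-butyl{[(2S,3S)-3-iodo-2,6-dimethylhept-6-en-1-yl]oxy}diphenylsilane F7.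
- Silver(I)-assisted substitution (AgOCOCF3, anhydrous H2O2 in Et2O, 0 °C) would give the hydroperoxide as both C3 epimers: tert-butyl{[(2S,3S)-3-hydroperoxy-2,6-dimethylhept-6-en-1-yl]oxy}diphenylsilane F8 and tert-butyl{[(2S,3R)-3-hydroperoxy-2,6-dimethylhept-6-en-1-yl]oxy}diphenylsilane F9. Because C2 is fixed, these are diastereomers and can be separated by chromatography.
- Peroxyacetalisation of F8 with dihydropyran 8 (PPTS, CH2Cl2) returns 12.

Step 2. The 1,1-disubstituted olefin may be hydrogenated or migrate through Ru–H species during ketone reduction. The fallback runs from 3 back to 4: enzymatic reduction with an (R)-selective ketoreductase (NADP+, i-PrOH, pH 7 buffer, 30 °C), a carbonyl-specific hydride transfer that cannot touch the olefin. It makes no new compound (F0).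

**Further compounds**

F1 | step 13 | methyl (2R,3S)-3-hydroperoxy-2-methyl-5-(2-methyloxiran-2-yl)pentanoate (both oxirane epimers) | COC(=O)[C@H](C)[C@@H](OO)CCC1(C)CO1
F2 | step 13 | methyl (2R)-2-[(3S,6S)-6-(hydroxymethyl)-6-methyl-1,2-dioxan-3-yl]propanoate | COC(=O)[C@H](C)[C@@H]1CC[C@@](C)(CO)OO1
F3 | step 13 | methyl (2R)-2-[(3S,6R)-6-(hydroxymethyl)-6-methyl-1,2-dioxan-3-yl]propanoate | COC(=O)[C@H](C)[C@@H]1CC[C@](C)(CO)OO1
F4 | step 13 | methyl (2R)-2-[(3S,6S)-6-formyl-6-methyl-1,2-dioxan-3-yl]propanoate | COC(=O)[C@H](C)[C@@H]1CC[C@@](C)(C=O)OO1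
F5 | step 13 | [(2E,6E)-3,7,11-trimethyldodeca-2,6,10-trien-1-yl]triphenylphosphonium bromide | [Br-].CC(C)=CCC/C(C)=C/CC/C(C)=C/C[P+](c1ccccc1)(c1ccccc1)c1ccccc1
F6 | step 13 | methyl (2R)-2-[(3S,6S)-6-methyl-6-[(3E,7E)-4,8,12-trimethyltrideca-1,3,7,11-tetraen-1-yl]-1,2-dioxan-3-yl]propanoate (1E/1Z mixture) | COC(=O)[C@H](C)[C@@H]1CC[C@@](C)(C=C/C=C(\C)CC/C=C(\C)CCC=C(C)C)OO1
F7 | step 7 | tert-butyl{[(2S,3S)-3-iodo-2,6-dimethylhept-6-en-1-yl]oxy}diphenylsilane | CC(C)(C)[Si](c1ccccc1)(c1ccccc1)OC[C@H](C)[C@@H](I)CCC(C)=C
F8 | step 7 | tert-butyl{[(2S,3S)-3-hydroperoxy-2,6-dimethylhept-6-en-1-yl]oxy}diphenylsilane | CC(C)(C)[Si](c1ccccc1)(c1ccccc1)OC[C@H](C)[C@@H](OO)CCC(C)=C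
F9 | step 7 | tert-butyl{[(2S,3R)-3-hydroperoxy-2,6-dimethylhept-6-en-1-yl]oxy}diphenylsilane | CC(C)(C)[Si](c1ccccc1)(c1ccccc1)OC[C@H](C)[C@H](OO)CCC(C)=C
F0 | step 2 | none | none
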